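**Plan**

- Retrosynthesis: after the three MOM ethers are removed, the bonds C4a–C5 and C8–C8a of each of the three naphthalenes are cut (six C–C bonds). Every naphthalene has its methoxy ring (C5–C8, OMe on C8) fused beside the oxygen on C1, which is the pattern a 3-oxygenated aryne and 3-methoxy-2-pyrone give after loss of CO2.
- This leaves a terphenyl of three resorcinol rings with three ortho-silylaryl triflate units. Its two biaryl bonds are cut next (Suzuki–Miyaura) into a central dibromide and an outer boronate, both made from 4-bromoresorcinol.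
- Forward: the outer ring is protected, silylated between its oxygens and borylated; the central ring is brominated and protected; the two biaryl bonds are joined and the central ring is silylated.
- The three carbamates are then changed to triflates, the three methoxy-bearing benzo rings close in one operation, and MOM removal ends the route.
- Stereochemistry: the target has no stereocentre and its SMILES fixes no axis, so nothing has to be controlled.

Key step: step 12

Assumption: the two naphthyl–naphthyl axes are taken as not configurationally defined and are left uncontrolled.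
Assumption: the three silyl triflate units of 13 need not react in a fixed order; intermediates 16 to 23 are drawn for the order outer ring beside the MOM-bearing central carbon, other outer ring, central ring, and any other order gives the same product 24.
Assumption: in steps that repeat one reaction at two or three like sites (steps 7, 9, 10 and 13) the partly converted species are not numbered.

**Route**

Step 1
Reactants: 1 4-bromobenzene-1,3-diol
Product: 2 2-bromo-5-(methoxymethoxy)phenol
Conditions: MOMCl (1.0 equiv), K2CO3, acetone, 0 °C to rt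
Reagents that add atoms: chloromethyl methyl ether, COCCl
Why: Williamson-type O-alkylation with one equivalent of MOMCl should take place at the hydroxyl para to bromine, since the hydroxyl next to bromine is more hindered and hydrogen-bonded (the selectivity known from monobenzylation of this diol), and the bis-ether is separable.

Step 2
Reactants: 2 2-bromo-5-(methoxymethoxy)phenol
Product: 3 2-bromo-5-(methoxymethoxy)phenyl diethylcarbamate
Conditions: ClC(O)NEt2, K2CO3, MeCN, reflux
Reagents that add atoms: N,N-diethylcarbamoyl chloride, CCN(CC)C(Cl)=O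
Why: O-carbamoylation of the remaining phenol under carbonate base installs the strongest oxygen directing group for ortho-metalation and leaves the base-stable MOM ether untouched.

Step 3
Reactants: 3 2-bromo-5-(methoxymethoxy)phenyl diethylcarbamate
Product: 5 6-bromo-3-(methoxymethoxy)-2-(trimethylsilyl)phenyl diethylcarbamate, via aryllithium 4 (not isolated)
Conditions: LDA (1.2 equiv), THF, −78 °C; TMSCl, −78 °C to rt
Reagents that add atoms: chlorotrimethylsilane, C[Si](C)(C)Cl
Why: Directed ortho-metalation removes the C–H flanked by the carbamate and the MOM ether (two cooperating directing groups), the amide base does not exchange the aryl bromide at −78 °C, and silylation at that temperature precedes any anionic Fries rearrangement.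

Step 4
Reactants: 5 6-bromo-3-(methoxymethoxy)-2-(trimethylsilyl)phenyl diethylcarbamate
Product: 6 3-(methoxymethoxy)-6-(4,4,5,5-tetramethyl-1,3,2-dioxaborolan-2-yl)-2-(trimethylsilyl)phenyl diethylcarbamate
Conditions: B2pin2, PdCl2(dppf) (5 mol%), KOAc, 1,4-dioxane, 90 °C
Reagents that add atoms: bis(pinacolato)diboron, CC1(C)OB(OC1(C)C)B1OC(C)(C)C(C)(C)O1
Why: Miyaura borylation of the aryl bromide under weak acetate base should leave the aryl–silicon bond, the carbamate and the MOM ether intact.

Step 5
Reactants: 2 2-bromo-5-(methoxymethoxy)phenol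
Product: 7 2,4-dibromo-5-(methoxymethoxy)phenol
Conditions: NBS (1.0 equiv), MeCN, −20 °C to 0 °C
Reagents that add atoms: N-bromosuccinimide, O=C1CCC(=O)N1Br
Why: Electrophilic aromatic bromination of the free phenol should go para to the hydroxyl (also ortho to the MOM ether) rather than to the crowded position between the two oxygens, which gives the unsymmetrically protected 4,6-dibromoresorcinol without a statistical step.

Step 6
Reactants: 7 2,4-dibromo-5-(methoxymethoxy)phenol
Product: 8 4,6-dibromo-3-(methoxymethoxy)phenyl diethylcarbamate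
Conditions: ClC(O)NEt2, K2CO3, MeCN, reflux
Reagents that add atoms: N,N-diethylcarbamoyl chloride, CCN(CC)C(Cl)=O
Why: O-carbamoylation as in step 2 gives the central ring its directing group and future triflate oxygen.

Step 7
Reactants: 6 3-(methoxymethoxy)-6-(4,4,5,5-tetramethyl-1,3,2-dioxaborolan-2-yl)-2-(trimethylsilyl)phenyl diethylcarbamate (2.4 equiv); 8 4,6-dibromo-3-(methoxymethoxy)phenyl diethylcarbamate
Product: 9 4,6-bis{2-[(diethylcarbamoyl)oxy]-4-(methoxymethoxy)-3-(trimethylsilyl)phenyl}-3-(methoxymethoxy)phenyl diethylcarbamate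
Conditions: Pd(OAc)2 (5 mol%), SPhos (10 mol%), K3PO4, toluene/H2O, 90 °C
Reagents that add atoms: none
Why: Twofold Suzuki–Miyaura coupling joins simple benzene rings across bonds that carry only one ortho oxygen substituent on each side, well within reach of a dialkylbiarylphosphine ligand, and diethylcarbamates, MOM ethers and aryl–silicon bonds tolerate aqueous phosphate.

Step 8
Reactants: 9 4,6-bis{2-[(diethylcarbamoyl)oxy]-4-(methoxymethoxy)-3-(trimethylsilyl)phenyl}-3-(methoxymethoxy)phenyl diethylcarbamate
Product: 11 4,6-bis{2-[(diethylcarbamoyl)oxy]-4-(methoxymethoxy)-3-(trimethylsilyl)phenyl}-3-(methoxymethoxy)-2-(trimethylsilyl)phenyl diethylcarbamate, via aryllithium 10 (not isolated)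
Conditions: s-BuLi (1.3 equiv), TMEDA, THF, −78 °C; TMSCl, −78 °C to rt
Reagents that add atoms: chlorotrimethylsilane, C[Si](C)(C)Cl
Why: Directed ortho-metalation should be selective because the only remaining C–H flanked by two oxygen directing groups is C2 of the central ring, while the outer carbamates have no free ortho position and resist addition at −78 °C.

Step 9
Reactants: 11 4,6-bis{2-[(diethylcarbamoyl)oxy]-4-(methoxymethoxy)-3-(trimethylsilyl)phenyl}-3-(methoxymethoxy)-2-(trimethylsilyl)phenyl diethylcarbamate
Product: 12 4,6-bis[2-hydroxy-4-(methoxymethoxy)-3-(trimethylsilyl)phenyl]-3-(methoxymethoxy)-2-(trimethylsilyl)phenol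
Conditions: LiAlH4 (excess), THF, 0 °C to reflux; aqueous potassium sodium tartrate work-up
Reagents that add atoms: none
Why: Hydride reduction of the carbamate carbonyl releases the phenoxide even from doubly ortho-substituted carbamates because the nucleophile is small, MOM ethers and aryl–silicon bonds are inert to it, and the non-acidic work-up avoids protodesilylation.

Step 10
Reactants: 12 4,6-bis[2-hydroxy-4-(methoxymethoxy)-3-(trimethylsilyl)phenyl]-3-(methoxymethoxy)-2-(trimethylsilyl)phenol
Product: 13 3-(methoxymethoxy)-4,6-bis{4-(methoxymethoxy)-2-[(trifluoromethanesulfonyl)oxy]-3-(trimethylsilyl)phenyl}-2-(trimethylsilyl)phenyl trifluoromethanesulfonate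
Conditions: Tf2O (3.6 equiv), pyridine, CH2Cl2, 0 °C
Reagents that add atoms: trifluoromethanesulfonic anhydride, O=S(=O)(OS(=O)(=O)C(F)(F)F)C(F)(F)F
Why: O-sulfonylation of ortho-silylphenols with triflic anhydride and pyridine is the standard entry to ortho-silylaryl triflates, and the buffered medium at 0 °C spares the MOM ethers.

Step 11
Reactants: 14 3-hydroxy-2H-pyran-2-one
Product: 15 3-methoxy-2H-pyran-2-one
Conditions: MeI, K2CO3, acetone, rt
Reagents that add atoms: iodomethane, CI
Why: Williamson O-methylation of the acidic enolic hydroxyl proceeds under mild carbonate conditions that do not open the pyrone ring.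

Step 12
Reactants: 13 3-(methoxymethoxy)-4,6-bis{4-(methoxymethoxy)-2-[(trifluoromethanesulfonyl)oxy]-3-(trimethylsilyl)phenyl}-2-(trimethylsilyl)phenyl trifluoromethanesulfonate; 15 3-methoxy-2H-pyran-2-one (9 equiv)
Product: 24 8-methoxy-1-(methoxymethoxy)-2,4-bis[5-methoxy-4-(methoxymethoxy)naphthalen-1-yl]naphthalene, via first aryne 16 (not isolated), via first bridged lactone 17 (not isolated), via mono-annulated bis(silyl triflate) 18 (not isolated), via second aryne 19 (not isolated), via second bridged lactone 20 (not isolated), via bis-annulated silyl triflate 21 (not isolated), via third aryne 22 (not isolated), via third bridged lactone 23 (not isolated)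
Conditions: CsF (12 equiv), MeCN, rt, then 60 °C
Reagents that add atoms: none
Why: Proposed new method: fluoride attacks each trimethylsilyl group and the aryl anion expels the neighbouring triflate, so three 3-(methoxymethoxy)arynes arise one after another on separate rings; each adds across C3 and C6 of 3-methoxy-2-pyrone in a [4+2] cycloaddition and the bridged lactone then loses CO2 in a retro-[4+2] step. The closest known reaction type is the single Diels-Alder reaction of an aryne from an ortho-silylaryl triflate with a 2-pyrone followed by CO2 extrusion to a naphthalene; new here are three such events on one terphenyl and the pairing of an unsymmetrical 3-alkoxy-6-arylaryne with 3-methoxy-2-pyrone. Each of the three new benzene rings is closed by an intermolecular [4+2] cycloaddition that forms C4a–C5 and C8–C8a together, and aromatisation by loss of CO2 makes each closure irreversible. No stereocentre is formed. The step needs one orientation in every cycloaddition, with the methoxy-bearing C3 of the pyrone on the aryne carbon next to the MOM ether: the inductive effect of the alkoxy group makes the remote aryne carbon the more electrophilic one, the donor methoxy group on C3 makes the far terminus C6 the nucleophilic end of the diene (the polarity that governs additions of 2-methoxyfuran to 3-alkoxyarynes), and the bulkier C3 terminus is kept away from the aryl-flanked carbon. An excess of pyrone and slow aryne release at room temperature should keep each aryne from reacting with anything else.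

Step 13
Reactants: 24 8-methoxy-1-(methoxymethoxy)-2,4-bis[5-methoxy-4-(methoxymethoxy)naphthalen-1-yl]naphthalene
Product: 25 2,4-bis(4-hydroxy-5-methoxynaphthalen-1-yl)-8-methoxynaphthalen-1-ol
Conditions: HCl, MeOH/THF, 40 °C, under argon
Reagents that add atoms: none
Why: Acid-catalysed acetal cleavage with transfer of the methylene unit to methanol removes the three MOM ethers while the aryl methyl ethers stay in place.

**Compound list**

1 | 4-bromobenzene-1,3-diol | Oc1ccc(Br)c(O)c1 | starting material
2 | 2-bromo-5-(methoxymethoxy)phenol | COCOc1ccc(Br)c(O)c1 | intermediate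
3 | 2-bromo-5-(methoxymethoxy)phenyl diethylcarbamate | CCN(CC)C(=O)Oc1cc(OCOC)ccc1Br | intermediate
4 | aryllithium: 3 lithiated at the carbon between the carbamate and the MOM ether | CCN(CC)C(=O)Oc1c([Li])c(OCOC)ccc1Br | intermediate
5 | 6-bromo-3-(methoxymethoxy)-2-(trimethylsilyl)phenyl diethylcarbamate | CCN(CC)C(=O)Oc1c([Si](C)(C)C)c(OCOC)ccc1Br | intermediate
6 | 3-(methoxymethoxy)-6-(4,4,5,5-tetramethyl-1,3,2-dioxaborolan-2-yl)-2-(trimethylsilyl)phenyl diethylcarbamate | CCN(CC)C(=O)Oc1c([Si](C)(C)C)c(OCOC)ccc1B1OC(C)(C)C(C)(C)O1 | intermediate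
7 | 2,4-dibromo-5-(methoxymethoxy)phenol | COCOc1cc(O)c(Br)cc1Br | intermediate
8 | 4,6-dibromo-3-(methoxymethoxy)phenyl diethylcarbamate | CCN(CC)C(=O)Oc1cc(OCOC)c(Br)cc1Br | intermediate
9 | 4,6-bis{2-[(diethylcarbamoyl)oxy]-4-(methoxymethoxy)-3-(trimethylsilyl)phenyl}-3-(methoxymethoxy)phenyl diethylcarbamate | CCN(CC)C(=O)Oc1cc(OCOC)c(-c2ccc(OCOC)c([Si](C)(C)C)c2OC(=O)N(CC)CC)cc1-c1ccc(OCOC)c([Si](C)(C)C)c1OC(=O)N(CC)CC | intermediate
10 | aryllithium: 9 lithiated at C2 of the central ring | CCN(CC)C(=O)Oc1c([Li])c(OCOC)c(-c2ccc(OCOC)c([Si](C)(C)C)c2OC(=O)N(CC)CC)cc1-c1ccc(OCOC)c([Si](C)(C)C)c1OC(=O)N(CC)CC | intermediate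
11 | 4,6-bis{2-[(diethylcarbamoyl)oxy]-4-(methoxymethoxy)-3-(trimethylsilyl)phenyl}-3-(methoxymethoxy)-2-(trimethylsilyl)phenyl diethylcarbamate | CCN(CC)C(=O)Oc1c([Si](C)(C)C)c(OCOC)c(-c2ccc(OCOC)c([Si](C)(C)C)c2OC(=O)N(CC)CC)cc1-c1ccc(OCOC)c([Si](C)(C)C)c1OC(=O)N(CC)CC | intermediate
12 | 4,6-bis[2-hydroxy-4-(methoxymethoxy)-3-(trimethylsilyl)phenyl]-3-(methoxymethoxy)-2-(trimethylsilyl)phenol | Oc1c([Si](C)(C)C)c(OCOC)c(-c2ccc(OCOC)c([Si](C)(C)C)c2O)cc1-c1ccc(OCOC)c([Si](C)(C)C)c1O | intermediate
13 | 3-(methoxymethoxy)-4,6-bis{4-(methoxymethoxy)-2-[(trifluoromethanesulfonyl)oxy]-3-(trimethylsilyl)phenyl}-2-(trimethylsilyl)phenyl trifluoromethanesulfonate | FC(F)(F)S(=O)(=O)Oc1c([Si](C)(C)C)c(OCOC)c(-c2ccc(OCOC)c([Si](C)(C)C)c2OS(=O)(=O)C(F)(F)F)cc1-c1ccc(OCOC)c([Si](C)(C)C)c1OS(=O)(=O)C(F)(F)F | intermediate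
14 | 3-hydroxy-2H-pyran-2-one | O=c1occcc1O | starting material
15 | 3-methoxy-2H-pyran-2-one | COc1cccoc1=O | intermediate
16 | first aryne: 13 in which the outer ring beside the MOM-bearing central carbon has lost Me3Si and OTf (2,3-didehydro-4-(methoxymethoxy)phenyl group) | FC(F)(F)S(=O)(=O)Oc1c([Si](C)(C)C)c(OCOC)c(C2=CC=C(OCOC)C#C2)cc1-c1ccc(OCOC)c([Si](C)(C)C)c1OS(=O)(=O)C(F)(F)F | intermediate
17 | first bridged lactone: [4+2] adduct of 16 with 15, a benzo-fused 2-oxabicyclo[2.2.2]octadienone with the methoxy bridgehead beside the MOM-bearing carbon (racemic) | FC(F)(F)S(=O)(=O)Oc1c([Si](C)(C)C)c(OCOC)c(-c2ccc(OCOC)c3c2C4OC(=O)C3(OC)C=C4)cc1-c1ccc(OCOC)c([Si](C)(C)C)c1OS(=O)(=O)C(F)(F)F | intermediate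
18 | 3-(methoxymethoxy)-4-[5-methoxy-4-(methoxymethoxy)naphthalen-1-yl]-6-{4-(methoxymethoxy)-2-[(trifluoromethanesulfonyl)oxy]-3-(trimethylsilyl)phenyl}-2-(trimethylsilyl)phenyl trifluoromethanesulfonate | FC(F)(F)S(=O)(=O)Oc1c([Si](C)(C)C)c(OCOC)c(-c2ccc(OCOC)c3c(OC)cccc23)cc1-c1ccc(OCOC)c([Si](C)(C)C)c1OS(=O)(=O)C(F)(F)F | intermediate
19 | second aryne: 18 in which the remaining outer ring has lost Me3Si and OTf | FC(F)(F)S(=O)(=O)Oc1c([Si](C)(C)C)c(OCOC)c(-c2ccc(OCOC)c3c(OC)cccc23)cc1C1=CC=C(OCOC)C#C1 | intermediate
20 | second bridged lactone: [4+2] adduct of 19 with 15 (racemic) | FC(F)(F)S(=O)(=O)Oc1c([Si](C)(C)C)c(OCOC)c(-c2ccc(OCOC)c3c(OC)cccc23)cc1-c1ccc(OCOC)c2c1C3OC(=O)C2(OC)C=C3 | intermediate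
21 | 3-(methoxymethoxy)-4,6-bis[5-methoxy-4-(methoxymethoxy)naphthalen-1-yl]-2-(trimethylsilyl)phenyl trifluoromethanesulfonate | FC(F)(F)S(=O)(=O)Oc1c([Si](C)(C)C)c(OCOC)c(-c2ccc(OCOC)c3c(OC)cccc23)cc1-c1ccc(OCOC)c2c(OC)cccc12 | intermediate
22 | third aryne: 3-(methoxymethoxy)-4,6-bis[5-methoxy-4-(methoxymethoxy)naphthalen-1-yl]-1,2-didehydrobenzene | COCOC1=C(c2ccc(OCOC)c3c(OC)cccc23)C=C(c2ccc(OCOC)c3c(OC)cccc23)C#C1 | intermediate
23 | third bridged lactone: [4+2] adduct of 22 with 15 (racemic) | COCOc1c(-c2ccc(OCOC)c3c(OC)cccc23)cc(-c2ccc(OCOC)c3c(OC)cccc23)c2c1C1(OC)C=CC2OC1=O | intermediate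
24 | 8-methoxy-1-(methoxymethoxy)-2,4-bis[5-methoxy-4-(methoxymethoxy)naphthalen-1-yl]naphthalene | COc1cccc2c(-c3cc(-c4ccc(OCOC)c5c(OC)cccc45)c4cccc(OC)c4c3OCOC)ccc(OCOC)c12 | intermediate
25 | 2,4-bis(4-hydroxy-5-methoxynaphthalen-1-yl)-8-methoxynaphthalen-1-ol (CNP0528831.0) | COc1cccc2c(-c3cc(-c4ccc(O)c5c(OC)cccc45)c4cccc(OC)c4c3O)ccc(O)c12 | target

**Step count and risks**

Total steps: 13. Longest linear sequence: 10 steps (1, 2, 3, 4, 7, 8, 9, 10, 12, 13).

Steps most likely to fail:

1. Step 12 (Proposed new method). One or more of the three cycloadditions may take the reverse orientation, an outer-ring aryne may be intercepted by the oxygen of the neighbouring MOM ether before the pyrone arrives, or the threefold sequence may stop short. The fallback uses known chemistry, the head-to-head cycloaddition of 3-alkoxyarynes with 2-methoxyfuran and the hydrogenolysis of aryl triflates. It sets out from 13: CsF and excess 2-methoxyfuran in MeCN at rt should give the threefold oxygen-bridged ketal adduct F1, which opens under mild acid (silica gel or pyridinium p-toluenesulfonate) to the tris(naphthol) F2. In F2 each new ring carries its methoxy group peri to the MOM ether and a hydroxyl at the other end. Tf2O and pyridine would then give the tris(triflate) F3, and Pd(OAc)2, 1,1'-bis(diphenylphosphino)ferrocene, HCO2H and Et3N in DMF at 80 °C would remove the three triflates reductively, coming back to the route at 24.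

2. Step 7. Protodeboronation of the ortho-oxygenated boronate may outrun the second coupling, so that the sequence stalls after one biaryl bond. The fallback replaces the boron nucleophile by zinc and sets out from 5 (with 8): bromine–lithium exchange with n-BuLi in THF at −78 °C gives the aryllithium F4, and ZnCl2 converts it at that temperature into the arylzinc chloride F5. Negishi coupling of F5 with 8 (Pd2(dba)3, SPhos, THF, 60 °C) then comes back to the route at 9, without step 4.

3. Step 3. Deprotonation next to bromine may compete, with halogen migration, or the aryllithium may undergo anionic Fries rearrangement before it is silylated. The fallback postpones all silylation until the rings are joined and sets out from 3 (with 8): Miyaura borylation as in step 4 gives the silicon-free boronate F6, and Suzuki–Miyaura coupling with 8 as in step 7 gives the silicon-free terphenyl tris(carbamate) F7. Threefold directed ortho-metalation (s-BuLi, TMEDA, 4 equiv, THF, −78 °C) at the three positions flanked by carbamate and MOM ether gives the trilithiated terphenyl F8, and TMSCl silylates it, coming back to the route at 11.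

**Further compounds**

F1 | step 12 | threefold [4+2] adduct of the three arynes from 13 with 2-methoxyfuran (three 1-methoxy-1,4-epoxy-1,4-dihydro units, methoxy bridgeheads beside the MOM-bearing carbons) | COCOc1c(-c2ccc(OCOC)c3c2C2OC3(OC)C=C2)cc(-c2ccc(OCOC)c3c2C2OC3(OC)C=C2)c2c1C1(OC)C=CC2O1
F2 | step 12 | 6,8-bis[8-hydroxy-5-methoxy-4-(methoxymethoxy)naphthalen-1-yl]-4-methoxy-5-(methoxymethoxy)naphthalen-1-ol | COCOc1c(-c2ccc(OCOC)c3c(OC)ccc(O)c23)cc(-c2ccc(OCOC)c3c(OC)ccc(O)c23)c2c(O)ccc(OC)c12
F3 | step 12 | tris(trifluoromethanesulfonate) of F2 | COCOc1c(-c2ccc(OCOC)c3c(OC)ccc(OS(=O)(=O)C(F)(F)F)c23)cc(-c2ccc(OCOC)c3c(OC)ccc(OS(=O)(=O)C(F)(F)F)c23)c2c(OS(=O)(=O)C(F)(F)F)ccc(OC)c12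
F4 | step 7 | aryllithium from bromine–lithium exchange of 5 | CCN(CC)C(=O)Oc1c([Si](C)(C)C)c(OCOC)ccc1[Li]
F5 | step 7 | {2-[(diethylcarbamoyl)oxy]-4-(methoxymethoxy)-3-(trimethylsilyl)phenyl}zinc chloride | CCN(CC)C(=O)Oc1c([Si](C)(C)C)c(OCOC)ccc1[Zn]Cl
F6 | step 3 | 5-(methoxymethoxy)-2-(4,4,5,5-tetramethyl-1,3,2-dioxaborolan-2-yl)phenyl diethylcarbamate | CCN(CC)C(=O)Oc1cc(OCOC)ccc1B1OC(C)(C)C(C)(C)O1
F7 | step 3 | 4,6-bis{2-[(diethylcarbamoyl)oxy]-4-(methoxymethoxy)phenyl}-3-(methoxymethoxy)phenyl diethylcarbamate | CCN(CC)C(=O)Oc1cc(OCOC)c(-c2ccc(OCOC)cc2OC(=O)N(CC)CC)cc1-c1ccc(OCOC)cc1OC(=O)N(CC)CC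
F8 | step 3 | F7 lithiated on each ring at the carbon between carbamate and MOM ether | CCN(CC)C(=O)Oc1c([Li])c(OCOC)c(-c2ccc(OCOC)c([Li])c2OC(=O)N(CC)CC)cc1-c1ccc(OCOC)c([Li])c1OC(=O)N(CC)CC
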